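A closed, stirred vessel holds a substrate that opens to an intermediate, and several steps then compete for that intermediate.

| flask | substrate | first nucleophile | second nucleophile | temperature | time |
|---|---|---|---|---|---|
| north-west | 0.10 M | 4.00 equiv | 0.600 equiv | 10 °C | 50 s |
| west | 0.10 M | 4.00 equiv | 0.600 equiv | 25 °C | 50 s |
| north-east | 0.10 M | 4.00 equiv | 0.600 equiv | 40 °C | 50 s |

    substrate → intermediate (k1 = 0.0438 s⁻¹, Ea1 = 84.0 kJ mol⁻¹)
    first nucleophile + intermediate → target (k2 = 16.0 M⁻¹ s⁻¹, Ea2 = 44.0 kJ mol⁻¹)
    second nucleophile + intermediate → other capture product (k3 = 199 M⁻¹ s⁻¹, Ea3 = 37.0 kJ mol⁻¹)
    intermediate → solvolysis product (k4 = 1.19 s⁻¹, Ea4 = 61.0 kJ mol⁻¹)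
    intermediate → side product A (k5 = 0.928 s⁻¹, Ea5 = 76.0 kJ mol⁻¹)
    2 first nucleophile → self-condensation product (k6 = 0.0718 M⁻¹ s⁻¹, Ea6 = 51.0 kJ mol⁻¹)
    substrate + intermediate → side product B (k7 = 0.360 M⁻¹ s⁻¹, Ea7 = 58.0 kJ mol⁻¹)
    (constants at 25 °C)

* the flask that comes out highest in amount of target, in percent of the substrate charged, or "all alike" when all lie within 1.5 percentage points (north-west / west / north-east / all alike)
* target at the end, in percent of the substrate charged, north-west
* target at the end, in percent of the substrate charged, west
* target at the end, in percent of the substrate charged, north-east

- percentages count the substrate that a species holds: one side product B counts as two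
- two of one species on the left: rate k times its square, two consumed each time
- at 25 °C the constants are as listed, elsewhere as the activation energies make them

I start in west, at 25 °C, where the substrate has a half-life of 15.8 s. Let x be the fraction of its charge that the first nucleophile still has, and y the same for the second nucleophile. The two captures are then pseudo-first-order at any moment: the intermediate goes to target at 6.40 s⁻¹ times x, to other capture product at 11.9 s⁻¹ times y, and to solvolysis product and side product A together at 2.12 s⁻¹. Side product B costs 0.0360 s⁻¹ at the full substrate charge, far less than 2.12 s⁻¹, so I drop it. At the start the intermediate lasts 0.0489 s, far shorter than 15.8 s, so it sits at steady state, and target is converted substrate times a share: the target term over the sum of the terms. With x and y at one, that share is 31.3%. West converts 88.8% of its substrate in 50 s, so my first estimate is 27.8%.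

I doubt it: the nucleophiles do not stay at their charge. The first nucleophile has a first half-life of 17.4 s by self-condensation, beside 15.8 s for the substrate, so I expect the share to fall during the run. A better choice is the mid-run share, the share at the moment when half the substrate has gone. At 15.8 s I reckon the first nucleophile at x = 0.524, counting self-condensation and leaving out capture. The second nucleophile has paid for its start share of that converted substrate, which leaves y = 0.514. The mid-run share for west is therefore 28.9%, and the estimate becomes 25.7%.

Next objection: the other flasks have other constants. Recomputing the start share gives 29.7% in north-west and 31.7% in north-east, close to the 31.3% of west. So I carry the one mid-run share and let temperature act through conversion, as a rough rule, since the mid-run moment was reckoned for west. The substrate constant becomes 0.00728 s⁻¹ in north-west and 0.222 s⁻¹ in north-east, which gives conversions of 30.5% and >99.9%. My estimates are 8.81% for north-west and 28.9% for north-east, so my estimate for north-east stands above my estimate for west by 3.2 percentage points, more than the margin of 1.5 points.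

The forecast names north-east, with 7.9%, 24.9% and 29.2% for north-west, west and north-east, and its reckoning opens with “Treat the intermediate as steady state”.

The simulation gives 7.83% in north-west, 24.9% in west and 29.1% in north-east, so north-east comes out highest. West converted 88.8% of its substrate, and its target divided by that conversion is 28.0%, beside the 28.9% I carried. A neighbour, the north-west charge run at 35 °C, has 0.14% of its substrate left at the end, so the carried share gives 28.9%, and that flask holds 28.7% of target.

The numbers of this flask were set for the occasion; the run is a simulation.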